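## Retrosynthetic overview

1. Feature: on ring A the C8 substituent CH(propyl)CH2CO2Me stands ortho to the free 7-hydroxyl. The chain O7–C7–C8–CH–CH2–C(=O) is therefore a latent six-membered lactone, and the target is the methanolysis product of a 4-propyl-dihydrocoumarin (ring C) fused at C7/C8.
2. Key disconnection: ring C is cut at C8–CH and at O7–C(=O). This leads back to the 6-prenyl-5,7-dihydroxychromanone and hex-2-ynal, which are joined under a chiral triazolylidene that sets the R centre.
3. The C6 prenyl group comes from a 5-O-allyl ether by a Claisen shift to the only free ortho carbon and then cross-metathesis, with O7 masked as a MOM ether.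
4. Ring B (O1–C2–C3–C4) is cut at C3–C4. It is closed by carbene hydroacylation of an (S)-1-methylallyl aryl ether made by Mitsunobu inversion of (R)-but-3-en-2-ol, and C3 settles trans.
5. Ring order: A (bought), then B (step 3), then C (closed in step 10 and opened again in step 11).

Key step: step 10

Assumption: precedent does not fix the sense of induction of the aminoindanol triazolium salt on this new enol partner, so the cis salt, Cc1cc(C)c(c(C)c1)[N+]2=CN3C(=N2)COC4Cc5ccccc5C34.[Cl-], is used as whichever of its commercially available enantiomers delivers the R centre in a pilot run.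

Locants: chromanone numbering is O1, C2, C3, C4, C4a, C5–C8, C8a. Ring A is the benzene ring, ring B the dihydropyranone and ring C the temporary lactone.

## Route

Step 1
Reactants: 1 2,4,6-trihydroxybenzaldehyde
Product: 2 2-hydroxy-4,6-bis(methoxymethoxy)benzaldehyde
Conditions: MOMCl (2.1 equiv), iPr2NEt, CH2Cl2, 0 °C to rt
Reagents that add atoms: chloromethyl methyl ether (MOMCl), COCCl
Why: O-alkylation (MOM protection) takes the 4-hydroxyl and one of the two equivalent ortho hydroxyls, while the last ortho hydroxyl is held in a hydrogen bond to the formyl oxygen and stays free when only two equivalents of reagent are offered.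

Step 2
Reactants: 2 2-hydroxy-4,6-bis(methoxymethoxy)benzaldehyde; 3 (R)-but-3-en-2-ol
Product: 4 2-{[(2S)-but-3-en-2-yl]oxy}-4,6-bis(methoxymethoxy)benzaldehyde
Conditions: PPh3, DIAD, THF, −20 °C to rt
Reagents that add atoms: none
Why: In this Mitsunobu etherification the acidic salicylaldehyde-type phenol displaces the activated secondary allylic alcohol by SN2 with inversion, so the R alcohol gives the S aryl ether carbon that becomes C2, and the low temperature keeps SN2′ attack down.

Step 3
Reactants: 4 2-{[(2S)-but-3-en-2-yl]oxy}-4,6-bis(methoxymethoxy)benzaldehyde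
Product: 6 (2S,3S)-5,7-bis(methoxymethoxy)-2,3-dimethylchroman-4-one, via Breslow enaminol 5 (not isolated)
Conditions: 3-mesityl-5,6,7,8-tetrahydro-4H-cyclohepta[d]thiazol-3-ium perchlorate (20 mol %), DBU (25 mol %), 1,4-dioxane, 120 °C, sealed tube
Reagents that add atoms: none
Why: This is the carbene-catalysed intramolecular hydroacylation of an unactivated alkene known for 2-allyloxybenzaldehydes, in which enaminol 5 delivers its acyl carbon to the internal alkene carbon and its proton to the terminal carbon (6-exo closure of ring B), C2 is carried through untouched, and C3, being alpha to the new ketone, should settle under the amidine base as the diequatorial trans (3S) isomer.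

Step 4
Reactants: 6 (2S,3S)-5,7-bis(methoxymethoxy)-2,3-dimethylchroman-4-one
Product: 7 (2S,3S)-5-hydroxy-7-(methoxymethoxy)-2,3-dimethylchroman-4-one
Conditions: iodine (I2, 10 mol %), MeOH, rt, stopped at mono-cleavage
Reagents that add atoms: none
Why: In this mild acid-catalysed transacetalisation with methanol the MOM group peri to the C4 carbonyl should leave first, because the ketone assists its protonation and the freed phenol is locked in a six-membered hydrogen bond, so O7 stays masked and no separate re-protection is needed.

Step 5
Reactants: 7 (2S,3S)-5-hydroxy-7-(methoxymethoxy)-2,3-dimethylchroman-4-one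
Product: 8 (2S,3S)-5-(allyloxy)-7-(methoxymethoxy)-2,3-dimethylchroman-4-one
Conditions: allyl alcohol, PPh3, DIAD, THF, 0 °C to rt
Reagents that add atoms: allyl alcohol, C=CCO
Why: Mitsunobu etherification with a primary allylic alcohol alkylates the chelated 5-hydroxyl under neutral conditions, as is known for 5-hydroxyflavanones, so neither C3 nor the base-sensitive ring B is put at risk.

Step 6
Reactants: 8 (2S,3S)-5-(allyloxy)-7-(methoxymethoxy)-2,3-dimethylchroman-4-one
Product: 10 (2S,3S)-6-allyl-5-hydroxy-7-(methoxymethoxy)-2,3-dimethylchroman-4-one, via ortho-dienone 9 (not isolated)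
Conditions: Eu(fod)3 (10 mol %), PhCl, 120 °C, sealed tube
Reagents that add atoms: none
Why: This aromatic Claisen rearrangement is accelerated by the oxophilic complex Eu(fod)3 bound to the C4 carbonyl and O5, and since one ortho position of O5 is the ring-fusion carbon C4a the allyl group can reach only C6, after which dienone 9 re-aromatises by tautomerisation.

Step 7
Reactants: 10 (2S,3S)-6-allyl-5-hydroxy-7-(methoxymethoxy)-2,3-dimethylchroman-4-one
Product: 11 (2S,3S)-6-allyl-5,7-dihydroxy-2,3-dimethylchroman-4-one
Conditions: HCl (1.25 M in MeOH), 40 °C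
Reagents that add atoms: none
Why: Acid-catalysed acetal exchange removes the last MOM group at the allyl stage, because a monosubstituted alkene is not protonated by dilute methanolic HCl whereas a prenyl group between two phenols could close to a dimethylchroman.

Step 8
Reactants: 11 (2S,3S)-6-allyl-5,7-dihydroxy-2,3-dimethylchroman-4-one
Product: 12 (2S,3S)-5,7-dihydroxy-2,3-dimethyl-6-(3-methylbut-2-en-1-yl)chroman-4-one
Conditions: second-generation Grubbs catalyst (5 mol %), 1,4-benzoquinone (10 mol %), 2-methylbut-2-ene/CH2Cl2, 40 °C, sealed tube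
Reagents that add atoms: 2-methylbut-2-ene, CC=C(C)C
Why: Olefin cross-metathesis of the terminal alkene with an excess of the trisubstituted alkene exchanges =CH2 for =C(CH3)2, a standard allyl-to-prenyl conversion that tolerates free phenols and ketones, with benzoquinone suppressing alkene migration.

Step 9
Reactants: 13 hex-2-yn-1-ol
Product: 14 hex-2-ynal
Conditions: activated MnO2 (15 equiv), CH2Cl2, rt; filtered and used as a solution
Reagents that add atoms: none
Why: Heterogeneous MnO2 oxidation of a propargylic alcohol stops cleanly at the aldehyde and leaves the alkyne untouched.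

Step 10
Reactants: 12 (2S,3S)-5,7-dihydroxy-2,3-dimethyl-6-(3-methylbut-2-en-1-yl)chroman-4-one; 14 hex-2-ynal
Product: 17 (2S,3S,10R)-5-hydroxy-2,3-dimethyl-6-(3-methylbut-2-en-1-yl)-10-propyl-2,3,9,10-tetrahydro-4H,8H-pyrano[2,3-f]chromene-4,8-dione (the O7 lactone of the target acid), via hexenoyl azolium 15 (not isolated), via C8-alkylated acylazolium 16 (not isolated)
Conditions: cis-2-mesityl-5a,10b-dihydro-4H,6H-indeno[2,1-b][1,2,4]triazolo[4,3-d][1,4]oxazin-2-ium chloride (10 mol %, the enantiomer that gives (10R)-17), 14 (1.5 equiv), 4 Å MS, toluene, 40 °C, no added base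
Reagents that add atoms: none
Why: Proposed new method: the carbene adds to the formyl group of 14 and an internal redox through the allenol gives the (E)-α,β-unsaturated acylazolium 15, O7 of 12 adds to its carbonyl carbon and a [3,3] shift (or, with the same outcome, direct Michael attack) bonds C8 to the β-carbon, and proton shifts restore ring A and leave the saturated acylazolium 16. O7 then attacks the acyl carbon of 16 in a 6-exo-trig acyl substitution that closes lactone ring C and releases the carbene, so C8–CH and O7–C(=O) are both made in one flask. The closest known reaction type is the chiral-triazolylidene annulation of ynals with kojic acids, 2-naphthols and cyclic 1,3-dicarbonyl enols to dihydropyranones (Coates–Claisen type); a monocyclic acylphloroglucinol has not served as the enol partner, and the case for it is that the 7-hydroxyl is a vinylogous acid of the C4 ketone with an acidity near that of kojic acid, while C8, ortho to O1 and O7 and para to O5, is the nucleophilic α-carbon of that enol. The new stereocentre is set by the catalyst, whose indane wall covers one face of the acylazolium so that C8 meets the open face of the β-carbon, while C2 and C3 lie too far away to steer, and any S epimer is a diastereomer that chromatography can remove. Site selectivity is needed between C6 and C8 and between O5 and O7: C6 carries the prenyl group, and the 5-hydroxyl is locked in a hydrogen bond to the C4 ketone and has no free ortho carbon, so only the O7/C8 pair can give a six-membered ring. No strong acid or base is present, so the prenyl group, the epimerisable C3 and ring B should pass unchanged.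

Step 11
Reactants: 17 (2S,3S,10R)-5-hydroxy-2,3-dimethyl-6-(3-methylbut-2-en-1-yl)-10-propyl-2,3,9,10-tetrahydro-4H,8H-pyrano[2,3-f]chromene-4,8-dione
Product: 18 methyl (3R)-3-[(2S,3S)-5,7-dihydroxy-2,3-dimethyl-6-(3-methylbut-2-en-1-yl)-4-oxochroman-8-yl]hexanoate (target)
Conditions: MeOH, Et3N (2 equiv), 0 °C to rt; pH 5 buffer work-up, concentration below 30 °C
Reagents that add atoms: methanol, CO
Why: Base-promoted methanolysis (transesterification) of an aryl ester should open the lactone readily because the 7-phenoxide is stabilised by the para C4 ketone, and no stereocentre is touched since the benzylic carbon is beta to the ester carbonyl and the trans C2/C3 pair is already the thermodynamic arrangement.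

## Compound list

1 | 2,4,6-trihydroxybenzaldehyde | O=Cc1c(O)cc(O)cc1O | starting material
2 | 2-hydroxy-4,6-bis(methoxymethoxy)benzaldehyde | O=Cc1c(O)cc(OCOC)cc1OCOC | intermediate
3 | (R)-but-3-en-2-ol | C[C@@H](O)C=C | starting material
4 | 2-{[(2S)-but-3-en-2-yl]oxy}-4,6-bis(methoxymethoxy)benzaldehyde | C=C[C@H](C)Oc1cc(OCOC)cc(OCOC)c1C=O | intermediate
5 | Breslow enaminol of 4 and the N-mesityl cycloheptathiazolylidene (not isolated; enol geometry open) | C=C[C@H](C)Oc1cc(OCOC)cc(OCOC)c1C(O)=C1SC2=C(CCCCC2)N1c1c(C)cc(C)cc1C | intermediate
6 | (2S,3S)-5,7-bis(methoxymethoxy)-2,3-dimethylchroman-4-one | COCOc1cc(OCOC)c2c(c1)O[C@@H](C)[C@H](C)C2=O | intermediate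
7 | (2S,3S)-5-hydroxy-7-(methoxymethoxy)-2,3-dimethylchroman-4-one | COCOc1cc(O)c2c(c1)O[C@@H](C)[C@H](C)C2=O | intermediate
8 | (2S,3S)-5-(allyloxy)-7-(methoxymethoxy)-2,3-dimethylchroman-4-one | COCOc1cc(OCC=C)c2c(c1)O[C@@H](C)[C@H](C)C2=O | intermediate
9 | (2S,3S)-6-allyl-7-(methoxymethoxy)-2,3-dimethyl-2,3-dihydro-4H-chromene-4,5(6H)-dione, the ortho-dienone (not isolated; transient C6 centre open) | C=CCC1C(=O)C2=C(C=C1OCOC)O[C@@H](C)[C@H](C)C2=O | intermediate
10 | (2S,3S)-6-allyl-5-hydroxy-7-(methoxymethoxy)-2,3-dimethylchroman-4-one | C=CCc1c(O)c2c(cc1OCOC)O[C@@H](C)[C@H](C)C2=O | intermediate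
11 | (2S,3S)-6-allyl-5,7-dihydroxy-2,3-dimethylchroman-4-one | C=CCc1c(O)c2c(cc1O)O[C@@H](C)[C@H](C)C2=O | intermediate
12 | (2S,3S)-5,7-dihydroxy-2,3-dimethyl-6-(3-methylbut-2-en-1-yl)chroman-4-one | CC(C)=CCc1c(O)c2c(cc1O)O[C@@H](C)[C@H](C)C2=O | intermediate
13 | hex-2-yn-1-ol | CCCC#CCO | starting material
14 | hex-2-ynal | CCCC#CC=O | intermediate
15 | (E)-hex-2-enoyl derivative of the cis triazolium, chloride (not isolated; triazolium drawn without its configuration here, in 16 and in the overview) | CCC/C=C/C(=O)C1=[N+](c2c(C)cc(C)cc2C)N=C2COC3Cc4ccccc4C3N12.[Cl-] | intermediate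
16 | (3R)-3-[(2S,3S)-5,7-dihydroxy-2,3-dimethyl-6-prenyl-4-oxochroman-8-yl]hexanoyl derivative of the cis triazolium, chloride (not isolated) | CCC[C@H](CC(=O)C1=[N+](c2c(C)cc(C)cc2C)N=C2COC3Cc4ccccc4C3N12)c1c(O)c(CC=C(C)C)c(O)c2c1O[C@@H](C)[C@H](C)C2=O.[Cl-] | intermediate
17 | (2S,3S,10R)-5-hydroxy-2,3-dimethyl-6-(3-methylbut-2-en-1-yl)-10-propyl-2,3,9,10-tetrahydro-4H,8H-pyrano[2,3-f]chromene-4,8-dione | CCC[C@@H]1CC(=O)Oc2c(CC=C(C)C)c(O)c3c(c21)O[C@@H](C)[C@H](C)C3=O | intermediate
18 | methyl (3R)-3-[(2S,3S)-5,7-dihydroxy-2,3-dimethyl-6-(3-methylbut-2-en-1-yl)-4-oxochroman-8-yl]hexanoate | CCC[C@H](CC(=O)OC)c1c(O)c(CC=C(C)C)c(O)c2c1O[C@@H](C)[C@H](C)C2=O | target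

## Step count

- Total step count: 11.
- Longest linear sequence: 10 (steps 1–8, 10, 11). Step 9 is a one-step side branch.

## Steps most likely to fail

**1. Step 10.**
- What may go wrong: the 7-hydroxyl may be acylated without the C8–C bond ever forming. The phenol may add to the alkyne of the ynal in an oxa-Michael sense. The ketone-deactivated ring may react too slowly, or the facial selectivity at the β-carbon may be poor.
- Fallback (known chemistry, from 12 back to 17): the conjugate addition and lactonisation of phloroglucinols with alkylidene Meldrum's acids. Butanal and Meldrum's acid are condensed (Knoevenagel, pyrrolidinium acetate, benzene, rt) to 5-butylidene-2,2-dimethyl-1,3-dioxane-4,6-dione F1. Warming 12 with F1 in pyridine should bond C8 to the alkylidene carbon, after which O7 opens the dioxanedione ring and acetone and CO2 are lost in the same flask.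
- Outcome: no reagent controls the new centre, so 17 should form together with its epimer at the propyl-bearing carbon, the (2S,3S,10S)-lactone F2. Because C2 and C3 are fixed, the two are diastereomers; they are separated by chromatography and 17 goes on to step 11.

**2. Step 3.**
- What may go wrong: carbene addition to the electron-rich, doubly ortho-substituted aldehyde may be slow. Configurational purity at C2 may be lost through base-induced opening and re-closure of ring B. The 1-methylallyl ether may undergo a thermal Claisen shift at the reaction temperature.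
- Fallback (from 2 back to 6, bypassing 3, 4 and 5; C3 is set by a reagent instead): Brown crotylboration of 2 with two equivalents of (E)-crotyldiisopinocampheylborane (from trans-but-2-ene, nBuLi/KOtBu and (−)-Ipc2BOMe) in THF at −78 °C, with oxidative work-up. By the usual model this should give the anti homoallylic alcohol (1S,2S)-1-[2-hydroxy-4,6-bis(methoxymethoxy)phenyl]-2-methylbut-3-en-1-ol F3.
- Hg(OAc)2 in THF then closes ring B by 6-exo attack of the phenol on the internal alkene carbon, giving [(2R,3R,4S)-4-hydroxy-5,7-bis(methoxymethoxy)-3-methylchroman-2-yl]methylmercury acetate F4. Alkaline NaBH4 in the same flask reduces it to (2S,3R,4S)-5,7-bis(methoxymethoxy)-2,3-dimethylchroman-4-ol F5, in which the 2-methyl group should sit equatorial and trans to the 3-methyl group.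
- Dess–Martin periodinane (NaHCO3, CH2Cl2) oxidises the carbinol of F5 to ketone 6.

**3. Step 6.**
- What may go wrong: the simple allyl ether may need temperatures at which the allyl group is lost, moves on to C8 by a following Cope shift, or at which C3 epimerises.
- Fallback (from 7 back to 10, bypassing 8 and 9; a cross-coupling replaces the sigmatropic shift): iodination of 7 with BnMe3N·ICl2 and CaCO3 in CH2Cl2/MeOH at rt, steered ortho to the free 5-hydroxyl as known for 5-hydroxy-7-alkoxy flavonoids. This should give (2S,3S)-5-hydroxy-6-iodo-7-(methoxymethoxy)-2,3-dimethylchroman-4-one F6.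
- Stille coupling of F6 with allyltributylstannane under the zerovalent palladium complex Pd(PPh3)4 in DMF at 90 °C then gives 10.

## Further compounds

F1 | step 10 | 5-butylidene-2,2-dimethyl-1,3-dioxane-4,6-dione | CCCC=C1C(=O)OC(C)(C)OC1=O
F2 | step 10 | (2S,3S,10S)-5-hydroxy-2,3-dimethyl-6-(3-methylbut-2-en-1-yl)-10-propyl-2,3,9,10-tetrahydro-4H,8H-pyrano[2,3-f]chromene-4,8-dione | CCC[C@H]1CC(=O)Oc2c(CC=C(C)C)c(O)c3c(c21)O[C@@H](C)[C@H](C)C3=O
F3 | step 3 | (1S,2S)-1-[2-hydroxy-4,6-bis(methoxymethoxy)phenyl]-2-methylbut-3-en-1-ol | C=C[C@H](C)[C@H](O)c1c(O)cc(OCOC)cc1OCOC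
F4 | step 3 | [(2R,3R,4S)-4-hydroxy-5,7-bis(methoxymethoxy)-3-methylchroman-2-yl]methylmercury acetate | COCOc1cc(OCOC)c2c(c1)O[C@@H](C[Hg]OC(C)=O)[C@H](C)[C@@H]2O
F5 | step 3 | (2S,3R,4S)-5,7-bis(methoxymethoxy)-2,3-dimethylchroman-4-ol | COCOc1cc(OCOC)c2c(c1)O[C@@H](C)[C@H](C)[C@@H]2O
F6 | step 6 | (2S,3S)-5-hydroxy-6-iodo-7-(methoxymethoxy)-2,3-dimethylchroman-4-one | Ic1c(O)c2c(cc1OCOC)O[C@@H](C)[C@H](C)C2=O
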